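The amounts charged come first, and the steps thought possible are G + E -> X, G + J -> D, E <-> J, X <-> D and G -> Q.

| flask | E | J | G | remark | time |
|---|---|---|---|---|---|
| violet | 0.12 M | 0.12 M | 0.92 M | run made earlier |  |
| red | 0.46 M | 0.46 M | 0.92 M | run made earlier |  |
| flask | 0.23 M | 0.23 M | 0.920 M |  | 12 h |

| run | time / h | E / % | J / % | X / % |
|---|---|---|---|---|
| violet | 1.33 | 48.8 | 48.5 | 3.6 |
| violet | 3.00 | 47.4 | 45.3 | 4.9 |
| violet | 6.00 | 43.8 | 46.5 | 6.9 |
| violet | 10.0 | 40.1 | 40.4 | 12.2 |
| red | 0.833 | 48.5 | 49.4 | 0.5 |
| red | 2.00 | 48.0 | 46.2 | 1.0 |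
| red | 4.00 | 46.1 | 46.1 | 3.9 |
| red | 10.0 | 40.2 | 40.5 | 11.1 |

(scatter of a reading: 1 percentage point)
- G is single-handed; E and J are mirror images of each other, charged as a racemate, each of them at the stated concentration
- the numbers in the tables scatter by 1 percentage point (one standard deviation)
- steps thought possible: G + E -> X; G + J -> D; E <-> J; X <-> D; G -> Q
- an excess is the difference of the two amounts in percent of their sum
- an excess is below zero if the other one leads
- the handed part of G does not stay in what it makes, so the products of the two hands are mirror images too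
1. part of the E and J charged together that has reacted at 12 h
2. excess of X over D in the product at 12 h
3. excess of J over E among what is left of the two at 12 h

At 10.0 h violet keeps 80.5 % of its E and J and red 80.7 %, although red was charged with 3.83 times as much. So I read the fractional loss as not slowed by falling [E] and [J]. From the mean, 80.6 %, I carry one quantity: the fractional loss of E and J per hour and per mol/L of G, the pseudo-first-order constant divided by [G], 0.0234 L mol⁻¹ h⁻¹.

With [G] taken at its charge, as in that reading, I take the flask to start at 0.0216 h⁻¹. What can slow it is G, because each E or J lost takes one G, and the E and J together are half of the G charged. Unslowed, the loss at 12 h is 22.8 %, which brings G to 88.6 % of its charge. The mean slowing factor is then 94.3 %, so I reckon 21.7 % reacted. If G -> Q runs, this leans high, and no reading shows G.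

The forecast gives c = 23 %, above my 21.7 %, with eP = 20 % and eS = 1 %, seeing “little sign of G running out”.

The flask gives c = 19.9 %, eP = 36.4 % and eS = 0.849 %.

    G + E → X (k = 0.0327 L mol⁻¹ h⁻¹)
    G + J → D (k = 0.0129 L mol⁻¹ h⁻¹)
    E ⇌ J (k = 0.431 h⁻¹)
    X ⇌ D (k = 0.0127 h⁻¹)
    G → Q (k = 0.0108 h⁻¹)

At 12.0 h G stands at 79 % of its charge in the flask, below my 88.6 %. At 5.64 h in the flask, its half-life by G -> Q is 64 h, shorter than the 100 h by G + E -> X. With that G, 0.0234 L mol⁻¹ h⁻¹ gives 20.6 % for the flask. In the neighbour flask, with the same E and J and the same time but charged with 1.6 M of G, 79 % of it left, 0.0234 L mol⁻¹ h⁻¹ gives 33.1 %, and the computed result is 32.1 %.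

The runs were computed on assumed constants; scatter was added.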